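A flat curve is easily read as the ceiling of a flask's chemistry, yet the green run flattens at 13.8%, which is 19.3 mM of target, below the 0.112 M of coupling partner charged. The asked flask is the green run followed on.

| flask | starting material | second substrate | coupling partner | free catalyst | impurity | temperature | remark | time |
|---|---|---|---|---|---|---|---|---|
| green | 0.14 M | 0.14 M | 0.112 M | 0.14 mM | 0.12 mM | −20 °C | the very flask that is asked about, followed so far |  |
| grey | 0.14 M | 0.14 M | 0.112 M | 0.14 mM | 0.18 mM | −35 °C | run made earlier |  |
| flask | 0.14 M | 0.140 M | 0.112 M | 0.14 mM | 0.12 mM | −20 °C |  | 8.0 d |

- green (time / d: target / %): 0.625: 5.6; 1.04: 7.5; 1.67: 9.8; 2.50: 11.3; 3.00: 12.0; 5.00: 13.4; 8.00: 13.8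
- grey (time / d: target / %): 2.00: 3.8; 4.00: 4.6; 6.00: 5.2; 10.0: 5.9; 15.0: 5.8; 25.0: 6.3

(scatter of a reading: 0.3 percentage points)

- south-west: at 8.0 d add free catalyst, 100% of the amount charged, then wait 15 d
- north: at 8.0 d add coupling partner, 50.0% of the amount charged, then wait 15 d
- north-east: at 8.0 d raise the temperature by 25 K, then wait 15 d
- north-west: change nothing and wait 15 d more

- target, in percent of the starting material first charged, at 8.0 d
- what to do for the largest gain in target; "none" if nothing gains more than 2 percentage points (south-west / north / north-east / north-west / none)
- target present, in percent of the starting material first charged, after south-west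
- target present, in percent of the starting material first charged, after north

- the volume of additions can be left aside
- a reading or a percentage of target counts all its forms, free or not

The measure used here is the turnover number at the stall, N: c(target) made per c(free catalyst) charged. The green run gives N = 138, the grey run 63.0. The grey run is both colder and richer in impurity, so its lower value is put down to neither setting here.

My own reckoning, setting by setting:

1. Time. The green readings rise by 0.4 percentage points from 5.00 d to 8.00 d, close to the scatter of 0.3 points. Waiting should therefore gain less than 2 points, and the reading at 8.00 d serves as "now".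
2. Coupling partner. It is the limiting reagent of the charge, but the green curve stalled with less target than that charge. I take N to stay in place with more of it, so I expect a gain below 2 points.
3. Temperature. The two runs do not isolate it. I expect a gain below 2 points, and this is my least certain step.
4. Free catalyst. If a fresh dose repeats N, it adds 14 points, which gives 27.8%.

The forecast gives 13.9% now, south-west as best, 24% after south-west and 14.2% after north. It expects a smaller burst than mine: “Fresh catalyst should give a second burst, somewhat smaller because substrates are depleted”. My figure stands above its 24%.

The flask gives 13.9% now, 32.1% after south-west and 14.5% after north, and south-west has the largest gain, 18 points.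

    starting material + free catalyst ⇌ catalyst intermediate A (K = 61.0 /M, k = 0.0880 /M/s, Ea = 46.0 kJ/mol, ΔH = 10.0 kJ/mol)
    coupling partner + catalyst intermediate A → free catalyst + target (k = 0.0330 /M/s, Ea = 43.0 kJ/mol)
    second substrate + free catalyst ⇌ catalyst intermediate B (K = 260 /M, k = 0.0620 /M/s, Ea = 38.0 kJ/mol, ΔH = 29.0 kJ/mol)
    coupling partner + catalyst intermediate B → free catalyst + second product (k = 0.0660 /M/s, Ea = 58.0 kJ/mol)
    crystals ⇌ target, rate k5*(cs5 - [target]) while solid is left; crystals form when [target] > cs5 (solubility = 24.0 mM, k = 3.30 × 10⁻⁵ /s)
    free catalyst + impurity → spent catalyst A (k = 1.00 /M/s, Ea = 38.0 kJ/mol)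
    catalyst intermediate B → spent catalyst B (k = 8.60 × 10⁻⁶ /s, Ea = 77.0 kJ/mol)
    (constants at −20 °C)

At 8.00 d the impurity in the flask stood at 8.1% of its charge, or 0.00966 mM, against a dose of 0.140 mM of free catalyst. Counted as N, the target gained in the flask after that dose comes to 182 per free catalyst added, more than the 138 of the first charge. The neighbour charged with 0.56 M of second substrate reached 6.63% at 8.00 d, so its N at that time is 66.3, about half of the green run's.

The runs were computed for an exercise, and the scatter is random.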